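**Plan**
- Retrosynthesis: the three C–Br bonds of ring A (C3, C4, C5) and the isopropyl mask on the C1 hydroxyl are removed first. Ring B is then cut at C1'–C2' and C5'–C6'.
- Enabling feature: ring B is a 2,4-dibromophenyl ether. Its C2' and C4' bromines are 1,3-related exactly as the C3 and C5 bromines of 3,5-dibromo-2H-pyran-2-one, and C1' carries only the ether oxygen, as the oxygenated carbon of an aryl ethynyl ether does.
- Forward: ring A is taken intact from o-vanillin (O-isopropylation, Baeyer–Villiger, dichlorovinylation, elimination to the ynol ether). The pyranone comes from coumalic acid. Cycloaddition with loss of CO2 then builds ring B as the only ring made in the route.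
- Finish: BCl3 frees the phenol and Br2 fills the three open positions of ring A.
- Stereochemistry: the target is achiral and has no stereocentre. The only stereo-elements on the way are the E geometry of the dichlorovinyl ether and two transient bridgehead centres of the cycloadduct, and both disappear.

Key step: step 6

Remark: the order of bromine entry shown in steps 5 and 8 (and in the fallback for step 8) is the expected one; a different order would lead to the same products.

**Step 1**
Reactants: 1 o-vanillin (2-hydroxy-3-methoxybenzaldehyde)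
Product: 2 3-methoxy-2-(propan-2-yloxy)benzaldehyde
Conditions: 2-bromopropane, K2CO3, DMF, 60 °C
Reagents that add atoms: 2-bromopropane, CC(C)Br
Why: Williamson ether synthesis on the acidic ortho-formyl phenol; the isopropyl ether is chosen because it should survive peracid, n-BuLi and heat and can later be cleaved by BCl3 beside a methyl ether.

**Step 2**
Reactants: 2 3-methoxy-2-(propan-2-yloxy)benzaldehyde
Product: 4 3-methoxy-2-(propan-2-yloxy)phenol, via aryl formate 3 (not isolated)
Conditions: mCPBA, CH2Cl2, 0 °C → rt; aq NaHCO3 wash; then K2CO3 (cat.), MeOH, rt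
Reagents that add atoms: 3-chloroperoxybenzoic acid (mCPBA), O=C(OO)c1cccc(Cl)c1
Why: Baeyer–Villiger (Dakin-type) oxidation, in which the electron-rich ortho-alkoxyaryl group migrates in preference to hydride to give the formate, which mild methanolysis converts to the phenol.

**Step 3**
Reactants: 4 3-methoxy-2-(propan-2-yloxy)phenol; 5 trichloroethylene
Product: 7 1-{[(E)-1,2-dichloroethenyl]oxy}-3-methoxy-2-(propan-2-yloxy)benzene, via dichloroacetylene 6 (not isolated)
Conditions: K2CO3, DMF, 70 °C
Reagents that add atoms: none
Why: Known base-mediated dichlorovinylation of phenols: trichloroethylene loses HCl to dichloroacetylene, and anti addition of ArO–H across it should give the E-configured 1,2-dichlorovinyl ether.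

**Step 4**
Reactants: 7 1-{[(E)-1,2-dichloroethenyl]oxy}-3-methoxy-2-(propan-2-yloxy)benzene
Product: 10 1-(ethynyloxy)-3-methoxy-2-(propan-2-yloxy)benzene, via chloroethynyl ether 8 (not isolated), via lithium acetylide 9 (not isolated)
Conditions: n-BuLi (2.5 equiv), Et2O, −78 → −40 °C; then H2O, −40 → 0 °C; quick filtration through Et3N-deactivated silica, used at once
Reagents that add atoms: none
Why: Established dichlorovinyl ether to ynol ether conversion (deprotonation and loss of LiCl to the chloroalkyne, lithium–chlorine exchange, protonation); ring A carries only ethers and no halogen, so nothing else should react with n-BuLi at low temperature.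

**Step 5**
Reactants: 11 coumalic acid (2-oxo-2H-pyran-5-carboxylic acid)
Product: 13 3,5-dibromo-2H-pyran-2-one, via 3-bromocoumalic acid 12 (not isolated)
Conditions: NBS (2.5 equiv), LiOAc (cat.), MeCN–H2O, rt
Reagents that add atoms: N-bromosuccinimide, O=C1CCC(=O)N1Br
Why: Hunsdiecker-type bromodecarboxylation with NBS and catalytic LiOAc, known for this acid: electrophilic bromination at C3 of the coumalate, then ipso attack at C5 with loss of CO2.

**Step 6**
Reactants: 10 1-(ethynyloxy)-3-methoxy-2-(propan-2-yloxy)benzene; 13 3,5-dibromo-2H-pyran-2-one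
Product: 15 1-(2,4-dibromophenoxy)-3-methoxy-2-(propan-2-yloxy)benzene, via bridged lactone 14 (not isolated)
Conditions: 13 (1.5 equiv), toluene, 90 °C, sealed tube, acid-free glassware
Reagents that add atoms: none
Why: This is an inverse-electron-demand (4+2) cycloaddition followed by retro-(4+2) loss of CO2, the known pyranone–alkyne route to benzenes, with the dibromopyranone acting through its low LUMO toward an electron-rich 2π partner as it does toward enol ethers. The polarised ynol ether should deliver its nucleophilic terminal CH carbon to C6 of the pyranone and its oxygen-bearing carbon to the brominated C3, forming C5'–C6' and C1'–C2' in an intermolecular suprafacial six-membered closure to the 2-oxabicyclo[2.2.2]octadienone 14. Cycloreversion of 14 expels the O–C(=O) bridge as CO2 and closes ring B directly as a benzene ring, so no oxidation or elimination is needed and both ring B bromines arrive already in place. The two bridgehead centres of 14 are racemic and are destroyed on aromatisation, so no stereocentre has to be controlled. The selectivity needed is regiochemical (2,4- and not 3,5-dibromophenyl ether), and it should follow from matching the large HOMO coefficient at the ynol ether β-carbon with the large LUMO coefficient at pyranone C6, the orientation seen when vinyl ethers add to this diene. An excess of 13, moderate heat and an acid-free medium are meant to keep the labile ynol ether from hydrating or polymerising before it is consumed.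

**Step 7**
Reactants: 15 1-(2,4-dibromophenoxy)-3-methoxy-2-(propan-2-yloxy)benzene
Product: 17 2-(2,4-dibromophenoxy)-6-methoxyphenol, via aryloxydichloroborane 16 (not isolated)
Conditions: BCl3 (1 M in CH2Cl2, 1.5 equiv), CH2Cl2, −78 → 0 °C; then H2O
Reagents that add atoms: none
Why: Lewis acid dealkylation of an aryl isopropyl ether by BCl3, which at low temperature removes the secondary alkyl group as 2-chloropropane and is known to leave aryl methyl ethers, diaryl ethers and aryl bromides untouched.

**Step 8**
Reactants: 17 2-(2,4-dibromophenoxy)-6-methoxyphenol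
Product: 20 3,4,5-tribromo-2-(2,4-dibromophenoxy)-6-methoxyphenol, via monobromide 18 (not isolated), via dibromide 19 (not isolated)
Conditions: Br2 (3.3 equiv), AcOH, rt → 40 °C; aq NaHSO3 work-up
Reagents that add atoms: bromine, BrBr
Why: Electrophilic aromatic bromination in which every free position of ring A is ortho or para to an oxygen donor (C4 para to OH, C3 para to OMe, C5 para to OAr), as in the exhaustive bromination of guaiacol, while the non-phenolic, already dibrominated ring B should be far less reactive.

**Compound list**
1 | o-vanillin (2-hydroxy-3-methoxybenzaldehyde) | COc1cccc(C=O)c1O | starting material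
2 | 3-methoxy-2-(propan-2-yloxy)benzaldehyde | COc1cccc(C=O)c1OC(C)C | intermediate
3 | 3-methoxy-2-(propan-2-yloxy)phenyl formate (formed in the flask, step 2) | COc1cccc(OC=O)c1OC(C)C | intermediate
4 | 3-methoxy-2-(propan-2-yloxy)phenol | COc1cccc(O)c1OC(C)C | intermediate
5 | trichloroethylene (1,1,2-trichloroethene) | ClC=C(Cl)Cl | starting material
6 | dichloroacetylene (formed in the flask, step 3) | ClC#CCl | intermediate
7 | 1-{[(E)-1,2-dichloroethenyl]oxy}-3-methoxy-2-(propan-2-yloxy)benzene | Cl/C=C(/Cl)Oc1cccc(OC)c1OC(C)C | intermediate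
8 | 1-[(chloroethynyl)oxy]-3-methoxy-2-(propan-2-yloxy)benzene (formed in the flask, step 4) | ClC#COc1cccc(OC)c1OC(C)C | intermediate
9 | {[3-methoxy-2-(propan-2-yloxy)phenoxy]ethynyl}lithium (formed in the flask, step 4) | [Li]C#COc1cccc(OC)c1OC(C)C | intermediate
10 | 1-(ethynyloxy)-3-methoxy-2-(propan-2-yloxy)benzene | C#COc1cccc(OC)c1OC(C)C | intermediate
11 | coumalic acid (2-oxo-2H-pyran-5-carboxylic acid) | O=C(O)C1=COC(=O)C=C1 | starting material
12 | 3-bromo-2-oxo-2H-pyran-5-carboxylic acid (formed in the flask, step 5) | O=C(O)C1=COC(=O)C(Br)=C1 | intermediate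
13 | 3,5-dibromo-2H-pyran-2-one | O=C1OC=C(Br)C=C1Br | intermediate
14 | racemic 4,7-dibromo-5-[3-methoxy-2-(propan-2-yloxy)phenoxy]-2-oxabicyclo[2.2.2]octa-5,7-dien-3-one (one enantiomer drawn; formed in the flask, step 6) | O=C1O[C@@H]2C(Br)=C[C@@]1(Br)C(Oc3cccc(OC)c3OC(C)C)=C2 | intermediate
15 | 1-(2,4-dibromophenoxy)-3-methoxy-2-(propan-2-yloxy)benzene | COc1cccc(Oc2ccc(Br)cc2Br)c1OC(C)C | intermediate
16 | dichloro[2-(2,4-dibromophenoxy)-6-methoxyphenoxy]borane (formed in the flask, step 7) | COc1cccc(Oc2ccc(Br)cc2Br)c1OB(Cl)Cl | intermediate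
17 | 2-(2,4-dibromophenoxy)-6-methoxyphenol | COc1cccc(Oc2ccc(Br)cc2Br)c1O | intermediate
18 | 4-bromo-2-(2,4-dibromophenoxy)-6-methoxyphenol (formed in the flask, step 8) | COc1cc(Br)cc(Oc2ccc(Br)cc2Br)c1O | intermediate
19 | 3,4-dibromo-2-(2,4-dibromophenoxy)-6-methoxyphenol (formed in the flask, step 8) | COc1cc(Br)c(Br)c(Oc2ccc(Br)cc2Br)c1O | intermediate
20 | 3,4,5-tribromo-2-(2,4-dibromophenoxy)-6-methoxyphenol | COc1c(O)c(Oc2ccc(Br)cc2Br)c(Br)c(Br)c1Br | target

**Count**
Total steps: 8. Longest linear sequence: 7 steps (steps 1, 2, 3, 4, 6, 7, 8 from o-vanillin); the pyranone branch is step 5.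

**Steps most likely to fail**

Step 6. The terminal ynol ether may polymerise or hydrate faster than it adds to the pyranone, or the addition may lose regiocontrol. The fallback gives up the cycloaddition and makes the diaryl ether bond by nucleophilic aromatic substitution. It sets out from phenol 4, which is arylated with 4-bromo-1-fluoro-2-nitrobenzene (K2CO3, DMF, 80 °C) to give 1-(4-bromo-2-nitrophenoxy)-3-methoxy-2-(propan-2-yloxy)benzene F1. Reduction with Fe powder and NH4Cl in aqueous EtOH gives 5-bromo-2-[3-methoxy-2-(propan-2-yloxy)phenoxy]aniline F2. Diazotisation (NaNO2, aq HBr, 0 °C) gives 5-bromo-2-[3-methoxy-2-(propan-2-yloxy)phenoxy]benzenediazonium bromide F3, which is not isolated, and Sandmeyer bromination with CuBr places the ortho bromine and returns to the route at 15.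

Step 4. The terminal aryl ynol ether may be lost on isolation through acid-catalysed hydration or oligomerisation. The fallback keeps the cycloaddition but changes the dienophile to a silyl-capped one. It sets out from 7: the lithium acetylide 9, generated as before, is quenched with chlorotrimethylsilane instead of water to give the sturdier trimethyl({[3-methoxy-2-(propan-2-yloxy)phenoxy]ethynyl})silane F4. Heating F4 with 13 (o-xylene, 130 °C) should give, through the racemic bridged lactone 4,7-dibromo-5-[3-methoxy-2-(propan-2-yloxy)phenoxy]-6-(trimethylsilyl)-2-oxabicyclo[2.2.2]octa-5,7-dien-3-one F5 (not isolated) and loss of CO2, {3,5-dibromo-2-[3-methoxy-2-(propan-2-yloxy)phenoxy]phenyl}trimethylsilane F6. Fluoride-induced protodesilylation (TBAF, wet THF, 60 °C) removes the silyl group from C6' and returns to the route at 15.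

Step 8. Oxidation of the free phenol by bromine to quinonoid material may compete with the third substitution. The fallback reverses the order of the last two operations so that the oxygen stays masked during bromination. It sets out from 15: Br2 (3.5 equiv) in AcOH buffered with NaOAc at 50 °C should brominate ring A stepwise. The expected sequence runs through 1-bromo-2-(2,4-dibromophenoxy)-4-methoxy-3-(propan-2-yloxy)benzene F7 and 1,5-dibromo-2-(2,4-dibromophenoxy)-4-methoxy-3-(propan-2-yloxy)benzene F8 (neither isolated) to 1,2,3-tribromo-4-(2,4-dibromophenoxy)-6-methoxy-5-(propan-2-yloxy)benzene F9. BCl3 in CH2Cl2 (−78 → 0 °C) then cleaves the isopropyl ether through dichloro[3,4,5-tribromo-2-(2,4-dibromophenoxy)-6-methoxyphenoxy]borane F10 (not isolated), and aqueous work-up returns to the route at the target 20.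

**Further compounds**
F1 | step 6 | 1-(4-bromo-2-nitrophenoxy)-3-methoxy-2-(propan-2-yloxy)benzene | COc1cccc(Oc2ccc(Br)cc2[N+](=O)[O-])c1OC(C)C
F2 | step 6 | 5-bromo-2-[3-methoxy-2-(propan-2-yloxy)phenoxy]aniline | COc1cccc(Oc2ccc(Br)cc2N)c1OC(C)C
F3 | step 6 | 5-bromo-2-[3-methoxy-2-(propan-2-yloxy)phenoxy]benzenediazonium bromide | COc1cccc(Oc2ccc(Br)cc2[N+]#N)c1OC(C)C.[Br-]
F4 | step 4 | trimethyl({[3-methoxy-2-(propan-2-yloxy)phenoxy]ethynyl})silane | C[Si](C)(C)C#COc1cccc(OC)c1OC(C)C
F5 | step 4 | racemic 4,7-dibromo-5-[3-methoxy-2-(propan-2-yloxy)phenoxy]-6-(trimethylsilyl)-2-oxabicyclo[2.2.2]octa-5,7-dien-3-one (one enantiomer drawn) | O=C1O[C@@H]2C(Br)=C[C@@]1(Br)C(Oc3cccc(OC)c3OC(C)C)=C2[Si](C)(C)C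
F6 | step 4 | {3,5-dibromo-2-[3-methoxy-2-(propan-2-yloxy)phenoxy]phenyl}trimethylsilane | COc1cccc(Oc2c(Br)cc(Br)cc2[Si](C)(C)C)c1OC(C)C
F7 | step 8 | 1-bromo-2-(2,4-dibromophenoxy)-4-methoxy-3-(propan-2-yloxy)benzene | COc1ccc(Br)c(Oc2ccc(Br)cc2Br)c1OC(C)C
F8 | step 8 | 1,5-dibromo-2-(2,4-dibromophenoxy)-4-methoxy-3-(propan-2-yloxy)benzene | COc1c(Br)cc(Br)c(Oc2ccc(Br)cc2Br)c1OC(C)C
F9 | step 8 | 1,2,3-tribromo-4-(2,4-dibromophenoxy)-6-methoxy-5-(propan-2-yloxy)benzene | COc1c(OC(C)C)c(Oc2ccc(Br)cc2Br)c(Br)c(Br)c1Br
F10 | step 8 | dichloro[3,4,5-tribromo-2-(2,4-dibromophenoxy)-6-methoxyphenoxy]borane | COc1c(OB(Cl)Cl)c(Oc2ccc(Br)cc2Br)c(Br)c(Br)c1Br
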